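The data were computed for an exercise; scatter was added.

Turnovers per minute was the unit I wanted first: that figure, multiplied by [L] and by the run time, gives an amount of G in M.

| setting | alder | maple | amber | teal | blue | violet | green |
|---|---|---|---|---|---|---|---|
| Z | 0.20 M | 0.20 M | 0.20 M | 0.40 M | 0.80 M | 1.5 M | 3.0 M |
| L | 38 mM | 28 mM | 56 mM | 56 mM | 56 mM | 56 mM | 56 mM |
| remark | run made earlier | run made earlier |  |  |  |  |  |
| time |  |  | 1.5 h | 1.5 h | 1.5 h | 1.5 h | 1.5 h |

| run | time / min | G / % | Z / % |
|---|---|---|---|
| alder | 2.50 | 5 | 89 |
| alder | 6.00 | 12 | 79 |
| alder | 12.0 | 21 | 60 |
| alder | 20.0 | 34 | 45 |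
| maple | 2.50 | 1 | 92 |
| maple | 6.00 | 8 | 84 |
| maple | 12.0 | 17 | 68 |
| maple | 20.0 | 28 | 55 |

(scatter of a reading: 1.5 percentage points)

- what was read earlier has a scatter of 1.5 percentage points, one standard deviation
- a reading or a percentage of G counts all its forms, free or not
- the concentration of G that is asked is that of its free form alone
- "hardly changes" means that all values lie within two and a half points (for a concentration: within two and a half percent of the largest)
- a reading of Z is of its free form alone

- [G] (only what is free in solution) at the end for amber, teal, blue, violet, green, in this order
- the shape of the row from first to last (rises all the way / rises, then falls / falls, then rises / falls all the way / hardly changes)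

In maple at 2.50 min, Z and G together fell short of the charge by 7.00% while G stood at 1%. I read that gap as Z held on L, a form I call E, which put 50.0% of the L charged in that form. Dividing the rise of G up to 6.00 min by this E gave a turnover of 0.286 min⁻¹, a rough reading, since each reading scatters by 1.5 percentage points. Multiplied by 56 mM of L and 1.5 h, it made my budget, the G that the L of a flask makes in its run if L sits wholly as E (the ceiling rate taken over the time): 1.44 M. The later gap in alder, 21.0% at 20.0 min, I charged wholly to a pair of Z and G, called Q, leaving E out of that balance, and read its association constant as 17.9 M⁻¹.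

Two extremes could be solved in the head. With L mostly free, Z falls pseudo-first-order, and the integral leaves the same unconverted share at every charge, 6.36% from alder's rate scaled to 56 mM, so free G climbs with the charge. With L wholly held through the run, G in all its forms comes to the budget, provided the charge stands above it. Green then keeps 56 mM as E and 1.50 M as Z or Q, and that constant leaves [G] at 0.230 M. Maple's gap had put 50.0% of its L in E at a [Z] of 0.184 M, and green's charge stood far above that, so I put green near the second extreme and the small charges nearer the first, and I expected a rise, then a fall, turning near the budget.

The forecast differed, “assuming no saturation above” the lowest charge: 0.178 M, 0.353 M, 0.703 M, 1.315 M, 2.63 M, so that the row rises all the way. Its green value stood far above mine.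

Free G came out at 0.135 M, 0.209 M, 0.289 M, 0.320 M and 0.175 M, so the row rises, then falls, turning at a charge of 1.4 M.

    Z + L ⇌ E (K = 2.70 M⁻¹, k = 220 M⁻¹ h⁻¹)
    Z + G ⇌ Q, settled at all times (K = 18.0 M⁻¹)
    E → L + G (k = 23.0 h⁻¹)

At 1.50 h green held 80.5% of its charge in Q, each Q counting as two, with 46.1% as G in all its forms. Against the budget of 1.44 M, green's G in all its forms, 1.38 M, came to 96.0% of it, and violet's, from a charge of 1.5 M, to 59.6%.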